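The dihydropyran is cut at C1′–C1 and O–C10 (retro oxa-Diels–Alder). This gives (1E,4Z)-germacra-1(10),4-dien-11-ol and the o-quinone methide from 2,4-diformylphloroglucinol and isovaleraldehyde. C1=C10 and C4=C5 are then traced back to ketones at C1 and C5.
Enabling feature: in the ten-membered carbocycle C1–C10, the ring-fusion CH (C1) and the vinylic CH (C5) are 1,5-related, and each sits next to a methyl-bearing carbon (C10, C4). Joining C1 and C5 by a double bond folds this ring into the fused five- and seven-membered rings of (−)-guaiol, which already holds all fifteen carbons and the C7 centre with its CMe2OH group.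
Forward: ozonolysis of the C1=C5 ring-fusion alkene unveils the cyclodecane, and the C11 hydroxyl locks C5 as an oxolane ketal. C1 then becomes the E-alkene and C5 the Z-alkene, and the pyran ring closes last in a three-component cycloaddition.
Stereochemistry: C7 comes from guaiol. The C10 and C4 methine centres steer two Felkin–Anh reductions and are then spent in a syn-elimination (E) and an anti-elimination (Z). The E geometry gives the trans C1–H/C10–CH3 fusion, the C7-biased ring conformer selects the face, and the all-equatorial transition state sets C1′.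

Key step: step 1

Numbering: germacrane numbering is used for the terpenoid carbons. C1 is the ring-fusion CH, C4=C5 the alkene, C7 the CH bearing C11(CH3)2OH, C10 the C(CH3)–O carbon and C1′ the benzylic CH.
Assumption: the target is taken exactly as drawn, which is (1S,4Z,7R,10R,1′S) in this numbering, and commercial (−)-guaiol is taken as the (4S,7R,10S) isomer.

Step 1
Reactants: 1 (−)-guaiol
Product: 3 (2S,6S,9R)-9-(2-hydroxypropan-2-yl)-2,6-dimethylcyclodecane-1,5-dione, via secondary ozonide 2 (not isolated)
Conditions: O3, CH2Cl2, −78 °C (Sudan Red end point); then PPh3, −78 °C → rt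
Reagents that add atoms: ozone [O-][O+]=O
Why: Criegee ozonolysis: ozone adds as a 1,3-dipole to C1=C5, the only C=C of 1; the adduct cleaves and the two fragments, still tied by C2–C4, recombine to the bridged 1,2,4-trioxolane 2, whose O–O bond is reduced by PPh3 to leave ketones at C1 and C5. The closest known reactions are the ozonolyses of tetrasubstituted ring-fusion alkenes of hydroazulenes and Δ9,10-octalins to cyclodecanediones. No ring is closed by bond formation; the ten-membered ring C1–C10 appears because the bond shared by the five- and seven-membered rings is cut and their perimeter stays intact. No stereocentre is made, and C4, C7 and C10 are kept because cleavage and reduction run cold and neutral, so the α-methine centres cannot enolise. The selectivity needed is alkene over tertiary carbinol and C–H bonds, which the electron-rich tetrasubstituted alkene secures at −78 °C with an indicator-controlled end point; 3 is carried on without contact with base, which would start transannular aldolisation (C10 to C5, C6 to C1).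

Step 2
Reactants: 3 (2S,6S,9R)-9-(2-hydroxypropan-2-yl)-2,6-dimethylcyclodecane-1,5-dione
Product: 5 9-methoxy-4,8,11,11-tetramethyl-10-oxabicyclo[7.2.1]dodecan-5-one (C5 methyl ketal with C1 ketone free), via C5 hemiketal 4 (not isolated)
Conditions: MeOH, PPTS (10 mol %), 3 Å MS, rt
Reagents that add atoms: methanol CO
Why: Acid-catalysed mixed ketalisation (Fischer-glycosidation type): the C11 hydroxyl reaches only C5 through a five-membered ring (C1 would need a seven-membered one), methanol traps the oxocarbenium ion of 4, the medium-ring C1 ketone resists intermolecular ketalisation (I-strain), and the new centre is fixed as (5R) because the seven-carbon bridge C4–C8 can span the oxolane only in the cis sense.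

Step 3
Reactants: 5 9-methoxy-4,8,11,11-tetramethyl-10-oxabicyclo[7.2.1]dodecan-5-one
Product: 6 9-methoxy-4,8,11,11-tetramethyl-10-oxabicyclo[7.2.1]dodecan-5-ol, (1R)-carbinol with OH anti to the C10 methyl
Conditions: L-Selectride, THF, −78 → 0 °C; then H2O
Reagents that add atoms: none
Why: Felkin–Anh-controlled hydride reduction from the ring periphery: with C9 turned inward and antiperiplanar to the bulky hydride and the C10 methyl gauche to the carbonyl oxygen, the (1R)-alcohol should form, and the ketal is inert to hydride.

Step 4
Reactants: 6 9-methoxy-4,8,11,11-tetramethyl-10-oxabicyclo[7.2.1]dodecan-5-ol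
Product: 8 (4E)-9-methoxy-4,8,11,11-tetramethyl-10-oxabicyclo[7.2.1]dodec-4-ene (E-C1=C10), via sulfamate ester 7 (not isolated)
Conditions: Burgess reagent, benzene, 25 → 55 °C
Reagents that add atoms: none
Why: Burgess dehydration, a thermal syn-elimination (Ei) of 7: when C10–H eclipses the C1–O bond of the anti alcohol, C9 lies opposite C2, so loss of the tertiary hydrogen (Saytzeff orientation of the ion-pair-like transition state, helped by the syn-to-trans preference of ten-membered rings) should give the E-trisubstituted alkene under neutral conditions that spare the ketal, in which the tertiary alcohol stays hidden.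

Step 5
Reactants: 8 (4E)-9-methoxy-4,8,11,11-tetramethyl-10-oxabicyclo[7.2.1]dodec-4-ene
Product: 9 (2S,5E,9R)-9-(2-hydroxypropan-2-yl)-2,6-dimethylcyclodec-5-en-1-one
Conditions: PPTS (10 mol %), acetone–H2O, 0 °C → rt
Reagents that add atoms: water O
Why: Acid-catalysed ketal hydrolysis: the ketone-derived mixed ketal ionises under very mild acid and the large excess of water should trap the oxocarbenium ion before the transannular alkene can, giving a 5-oxogermacr-1(10)-ene of the stable curdione type with C4 and C7 untouched.

Step 6
Reactants: 9 (2S,5E,9R)-9-(2-hydroxypropan-2-yl)-2,6-dimethylcyclodec-5-en-1-one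
Product: 10 (1R,2S,5E,9R)-9-(2-hydroxypropan-2-yl)-2,6-dimethylcyclodec-5-en-1-ol, (5R)-carbinol with OH anti to the C4 methyl
Conditions: L-Selectride (excess), THF, −78 → 0 °C; then H2O
Reagents that add atoms: none
Why: Second Felkin–Anh/peripheral hydride reduction: C3 and C7 both lie on the inner face of the C5 carbonyl, so the hydride enters from outside past C4–H and should set (5R), while the unactivated E-alkene is inert.

Step 7
Reactants: 10 (1R,2S,5E,9R)-9-(2-hydroxypropan-2-yl)-2,6-dimethylcyclodec-5-en-1-ol
Product: 12 2-[(1R,3Z,7E)-4,8-dimethylcyclodeca-3,7-dien-1-yl]propan-2-ol, via C5 mesylate 11 (not isolated)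
Conditions: MsCl (1.1 equiv), Et3N, CH2Cl2, −30 °C; solvent exchange; DBU, toluene, 25 → 50 °C
Reagents that add atoms: none
Why: Chemoselective mesylation of the secondary alcohol followed by antiperiplanar E2 elimination: in the anti alcohol C4–H and C5–OMs are antiperiplanar in the conformer that holds C3 and C6 gauche, so loss of the Zaitsev hydrogen should give the ring-cis (Z) alkene (the cis-by-anti course usual in ten-membered rings); DBU in toluene disfavours ionisation and leaves the tertiary OH un-ionised, and backside attack by that OH would require a strained trans-bridged oxolane.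

Step 8
Reactants: 13 phloroglucinol
Product: 15 2,4,6-trihydroxybenzene-1,3-dicarbaldehyde (2,4-diformylphloroglucinol), via bis-iminium salt 14 (not isolated)
Conditions: POCl3 (2.2 equiv), DMF (2.2 equiv), EtOAc, 0 °C → rt; then ice-water
Reagents that add atoms: N,N-dimethylformamide CN(C)C=O; water O
Why: Double Vilsmeier–Haack formylation: the very electron-rich ring takes up two chloroiminium ions, the two iminium groups deactivate the third position, and water hydrolyses 14 to the dialdehyde; no stereocentre is involved.

Step 9
Reactants: 12 2-[(1R,3Z,7E)-4,8-dimethylcyclodeca-3,7-dien-1-yl]propan-2-ol; 15 2,4,6-trihydroxybenzene-1,3-dicarbaldehyde; 16 isovaleraldehyde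
Product: 18 CNP0570248.1, the (1S,4Z,7R,10R,1′S) trans-fused 6,8-diformyl-5,7-dihydroxy-4-isobutylchroman on the germacr-4-en-11-ol ring, via o-quinone methide 17 (not isolated)
Conditions: ethylenediammonium diacetate (20 mol %), THF, 4 Å MS, 25–35 °C, slow addition of 16
Reagents that add atoms: none
Why: Domino Knoevenagel condensation/inverse-electron-demand oxa-Diels–Alder reaction: the amine salt condenses 16 at the free ring position of 15 to the E-quinone methide 17, which adds suprafacially to the strained, more nucleophilic E-alkene C1=C10 rather than to the unstrained Z-alkene, with oxygen going to the more substituted C10; the E geometry fixes C1–H trans to C10–CH3, only the outer face of the E-alkene is open in the conformer that keeps the C7 substituent pseudo-equatorial (1S,10R), and the transition state with isobutyl, C2 and C9 equatorial on the nascent pyran gives 1′S.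

Compound list
1 | (−)-guaiol, 2-[(3S,5R,8S)-3,8-dimethyl-1,2,3,4,5,6,7,8-octahydroazulen-5-yl]propan-2-ol | C[C@H]1CC[C@H](CC2=C1CC[C@@H]2C)C(C)(C)O | starting material
2 | secondary ozonide, 1,2,4-trioxolane bridging C1 and C5 (bridgehead configuration open, lost on reduction) | C[C@H]1CC[C@H](CC23OOC1(O2)CC[C@@H]3C)C(C)(C)O | intermediate
3 | (2S,6S,9R)-9-(2-hydroxypropan-2-yl)-2,6-dimethylcyclodecane-1,5-dione | C[C@H]1CC[C@H](CC(=O)[C@@H](C)CCC1=O)C(C)(C)O | intermediate
4 | C5 hemiketal, 9-hydroxy-4,8,11,11-tetramethyl-10-oxabicyclo[7.2.1]dodecan-5-one | C[C@H]1CC[C@@H]2C[C@@](O)(OC2(C)C)[C@@H](C)CCC1=O | intermediate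
5 | 9-methoxy-4,8,11,11-tetramethyl-10-oxabicyclo[7.2.1]dodecan-5-one, (5R) methyl ketal | C[C@H]1CC[C@@H]2C[C@@](OC)(OC2(C)C)[C@@H](C)CCC1=O | intermediate
6 | 9-methoxy-4,8,11,11-tetramethyl-10-oxabicyclo[7.2.1]dodecan-5-ol, (1R,10S) anti | C[C@H]1CC[C@@H]2C[C@@](OC)(OC2(C)C)[C@@H](C)CC[C@H]1O | intermediate
7 | methyl N-(alkoxysulfonyl)carbamate of 6 (Burgess sulfamate ester) | C[C@H]1CC[C@@H]2C[C@@](OC)(OC2(C)C)[C@@H](C)CC[C@H]1OS(=O)(=O)NC(=O)OC | intermediate
8 | (4E)-9-methoxy-4,8,11,11-tetramethyl-10-oxabicyclo[7.2.1]dodec-4-ene | C/C1=C\CC[C@H](C)[C@@]2(OC)C[C@@H](CC1)C(C)(C)O2 | intermediate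
9 | (2S,5E,9R)-9-(2-hydroxypropan-2-yl)-2,6-dimethylcyclodec-5-en-1-one | C/C1=C\CC[C@H](C)C(=O)C[C@@H](CC1)C(C)(C)O | intermediate
10 | (1R,2S,5E,9R)-9-(2-hydroxypropan-2-yl)-2,6-dimethylcyclodec-5-en-1-ol | C/C1=C\CC[C@H](C)[C@H](O)C[C@@H](CC1)C(C)(C)O | intermediate
11 | C5 methanesulfonate of 10 | C/C1=C\CC[C@H](C)[C@H](OS(C)(=O)=O)C[C@@H](CC1)C(C)(C)O | intermediate
12 | 2-[(1R,3Z,7E)-4,8-dimethylcyclodeca-3,7-dien-1-yl]propan-2-ol, (1E,4Z)-germacra-1(10),4-dien-11-ol | C/C1=C/C[C@H](C(C)(C)O)CC/C(C)=C/CC1 | intermediate
13 | phloroglucinol | Oc1cc(O)cc(O)c1 | starting material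
14 | bis(dimethyliminium) salt of 15, dichlorophosphate counter-ions | C[N+](C)=Cc1c(O)cc(O)c(C=[N+](C)C)c1O.[O-]P(=O)(Cl)Cl.[O-]P(=O)(Cl)Cl | intermediate
15 | 2,4,6-trihydroxybenzene-1,3-dicarbaldehyde | O=Cc1c(O)cc(O)c(C=O)c1O | intermediate
16 | isovaleraldehyde (3-methylbutanal) | CC(C)CC=O | starting material
17 | (E)-o-quinone methide from 15 and 16 | CC(C)C/C=C1/C(=O)C(C=O)=C(O)C(C=O)=C1O | intermediate
18 | CNP0570248.1 | C/C1=C/C[C@H](C(C)(C)O)CC[C@@]2(C)Oc3c(C=O)c(O)c(C=O)c(O)c3[C@@H](CC(C)C)[C@@H]2CC1 | target

Total step count: 9. Longest linear sequence: 8 (steps 1–7 and 9).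

Steps most likely to fail

1. Step 4. Proton loss may occur from C2 instead of C10. The syn course may also erode if the ion pair separates, with transannular hydride shift or participation by a ketal oxygen.
The fallback sets out from 5 and returns at 8. It fixes both the position and the geometry of the alkene through two C–O bonds.
- Bromomagnesium diisopropylamide, TMSCl and Et3N would give the more substituted enol ether, C1-silyloxy C1=C10 enol ether F1.
- Buffered mCPBA (Rubottom oxidation) would give the 10-silyloxy ketone F2. It is drawn with oxygen in the place of the former C10–H. The C10 epimer would serve equally, because the next reduction is governed by the adjacent centre and both carbinol centres vanish.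
- L-Selectride, with C9 inward and the C10–O bond opposed to the carbonyl dipole, would give the silyloxy alcohol F3.
- K2CO3 in MeOH would give the trans-1,10-diol F4.
- Thiocarbonyldiimidazole would give the cyclic thionocarbonate F5.
- 1,3-Dimethyl-2-phenyl-1,3,2-diazaphospholidine at 40 °C (Corey–Winter olefination) would release 8 by stereospecific syn-cycloreversion.

2. Step 7. The base may deprotonate at C6. The mesylate may ionise with transannular participation of the E-alkene. The side-chain hydroxyl may form an ether.
The fallback sets out from 9 and returns at 12. It places no leaving group on an sp3 carbon.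
- Bromomagnesium diisopropylamide, TMSCl and Et3N would silylate the carbinol and give the thermodynamic, ring-cis tetrasubstituted enol ether, bis-silyl compound F6.
- MeLi followed by Comins' reagent would give the enol triflate F7.
- Pd(OAc)2, PPh3, HCO2H and Et3N in DMF would replace OTf by H with retention, giving the silyl ether of the dienol F8.
- K2CO3 in MeOH would give 12.

3. Step 9. The quinone methide may be intercepted by the enamine or enol of isovaleraldehyde. The buffer may promote transannular cyclisation of the diene. Facial and endo/exo selectivity may be incomplete.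
The fallback sets out from 15 and 16, uses 12, and returns at 18.
- Proline-catalysed three-component reductive alkylation of 15 with 16 and Hantzsch ester would give 2,4,6-trihydroxy-5-(3-methylbutyl)benzene-1,3-dicarbaldehyde F9.
- DDQ in nitromethane at 0 °C or below would then remove the benzylic hydride in the presence of 12 and generate 17 oxidatively. No aldehyde or amine is present, and the lower temperature should sharpen the selectivity of the cycloaddition to 18.

Further compounds
F1 | step 4 | C1-trimethylsilyloxy C1=C10 enol ether of 5 (ring-cis) | C/C1=C(O[Si](C)(C)C)/CC[C@H](C)[C@@]2(OC)C[C@@H](CC1)C(C)(C)O2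
F2 | step 4 | 10-trimethylsilyloxy ketone | C[C@@]1(O[Si](C)(C)C)CC[C@@H]2C[C@@](OC)(OC2(C)C)[C@@H](C)CCC1=O
F3 | step 4 | 10-trimethylsilyloxy (1R)-alcohol | C[C@@]1(O[Si](C)(C)C)CC[C@@H]2C[C@@](OC)(OC2(C)C)[C@@H](C)CC[C@H]1O
F4 | step 4 | trans-1,10-diol | C[C@@]1(O)CC[C@@H]2C[C@@](OC)(OC2(C)C)[C@@H](C)CC[C@H]1O
F5 | step 4 | cyclic 1,10-thionocarbonate | C[C@@]12CC[C@@H]3C[C@@](OC)(OC3(C)C)[C@@H](C)CC[C@H]1OC(=S)O2
F6 | step 7 | bis-trimethylsilyl compound, C5-silyloxy C4=C5 enol ether and C11 silyl ether | C/C1=C(O[Si](C)(C)C)/C[C@H](C(C)(C)O[Si](C)(C)C)CC/C(C)=C/CC1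
F7 | step 7 | C5 enol triflate, C11 silyl ether | C/C1=C(OS(=O)(=O)C(F)(F)F)/C[C@H](C(C)(C)O[Si](C)(C)C)CC/C(C)=C/CC1
F8 | step 7 | trimethylsilyl ether of 12 | C/C1=C/C[C@H](C(C)(C)O[Si](C)(C)C)CC/C(C)=C/CC1
F9 | step 9 | 2,4,6-trihydroxy-5-(3-methylbutyl)benzene-1,3-dicarbaldehyde | CC(C)CCc1c(O)c(C=O)c(O)c(C=O)c1O
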